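**Retrosynthetic overview**
- Laucapyranoid A ⇐ last step: a bromonium ion at C10–C11 of a rearranged-bisabolane methyl ketone is captured by the ketone oxygen and H-8 is lost. The bromonium ion is released with defined configuration from an enantiopure side-chain epoxide.
- Ring Br/Cl ⇐ a bromonium ion on the ring face cis to the side chain, released from a trans-diaxial bromohydrin (made from a ring epoxide) and opened by chloride.
- Rearranged skeleton ⇐ pinacol-type 1,2-shift of the cyclohexyl group from the acetyl carbon onto an inserted CH (β-oxido carbenoid), with the resulting enolate trapped by prenyl bromide.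
- Acetyl epoxide ⇐ (S)-limonene by face-selective ring epoxidation and ozonolysis.
- Ring order: the cyclohexane ring is bought with limonene; the dihydropyran ring is the only ring made and is closed in the final step.

Assumption: the biogenesis is taken as regular bisabolane → pinacol-type shift of the cyclohexyl group from C7 to C8 → methyl ketone → bromonium capture by the ketone oxygen, plus bromonium/chloride addition on the ring (bisabolane numbering: C7 = pyran C6, C8 = pyran C5, C10 = CHBr, C11 = CMe2).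

**Step 1**
Reactants: 1 (S)-(−)-limonene
Product: 2 (1S,4S,6R)-1-methyl-4-(prop-1-en-2-yl)-7-oxabicyclo[4.1.0]heptane (cis-limonene 1,2-oxide of the 4S series; epoxide oxygen trans to the isopropenyl group)
Conditions: 1,2:4,5-di-O-isopropylidene-β-D-erythro-2,3-hexodiulo-2,6-pyranose (Shi ketone, 0.3 equiv), KHSO5 (as Oxone, 2KHSO5·KHSO4·K2SO4), K2CO3, Bu4NHSO4, MeCN–CH2(OMe)2/aq. Na2B4O7 buffer (pH 10.5), 0 °C
Reagents that add atoms: potassium peroxymonosulfate, [K+].[O-]S(=O)(=O)OO
Why: Shi epoxidation, in which the dioxirane attacks the electron-rich trisubstituted ring alkene in preference to the 1,1-disubstituted isopropenyl group and the spiro transition state delivers oxygen in the same facial sense as for 1-phenylcyclohexene (R at the CH carbon), which here is the face trans to the C4 substituent and sets C1 and C6, while C4 comes from 1.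

**Step 2**
Reactants: 2 (1S,4S,6R)-1-methyl-4-(prop-1-en-2-yl)-7-oxabicyclo[4.1.0]heptane
Product: 4 1-[(1R,3S,6S)-6-methyl-7-oxabicyclo[4.1.0]heptan-3-yl]ethan-1-one, via ozonide 3 (not isolated)
Conditions: O3, CH2Cl2, −78 °C; then Me2S, −78 °C → rt
Reagents that add atoms: ozone, [O-][O+]=O
Why: Criegee ozonolysis of the only remaining alkene gives the methyl ketone, the epoxide is inert to ozone, and the neutral reductive work-up leaves the epimerisable centre next to the new carbonyl untouched (no new stereocentre).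

**Step 3**
Reactants: 4 1-[(1R,3S,6S)-6-methyl-7-oxabicyclo[4.1.0]heptan-3-yl]ethan-1-one; 5 dibromomethane; 6 1-bromo-3-methylbut-2-ene (prenyl bromide)
Product: 9 6-methyl-3-[(1R,3S,6S)-6-methyl-7-oxabicyclo[4.1.0]heptan-3-yl]hept-5-en-2-one (both C3 epimers), via lithium alkoxide 7 (not isolated), via lithium enolate 8 (not isolated)
Conditions: 5, lithium 2,2,6,6-tetramethylpiperidide (LiTMP), THF, −78 °C; n-BuLi, −78 → −20 °C; then 6, DMPU, −40 °C → rt
Reagents that add atoms: dibromomethane (5), BrCBr; 1-bromo-3-methylbut-2-ene (6), CC(C)=CCBr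
Why: Nozaki–Yamamoto β-oxido carbenoid homologation, in which LiCHBr2 adds to the ketone, Br/Li exchange triggers a pinacol-type 1,2-shift of the secondary cyclohexyl carbon (better migrating group than methyl, retention at the migrating carbon), and the regiodefined enolate is C-alkylated by prenyl bromide; the new C3 centre forms as a mixture that is erased in step 7.

**Step 4**
Reactants: 9 6-methyl-3-[(1R,3S,6S)-6-methyl-7-oxabicyclo[4.1.0]heptan-3-yl]hept-5-en-2-one
Product: 11 3-[(1S,3R,4R)-4-bromo-3-hydroxy-4-methylcyclohexyl]-6-methylhept-5-en-2-one, via trimethylsilyl ether 10 (not isolated)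
Conditions: Me3SiBr, CH2Cl2, −78 °C; aq. NaHCO3; then pyridinium p-toluenesulfonate (cat.), MeOH, 0 °C
Reagents that add atoms: bromotrimethylsilane, C[Si](C)(C)Br
Why: silyl bromide opening of the epoxide is trans-diaxial (Fürst–Plattner) and Markovnikov, so bromide enters the tertiary carbon anti to oxygen and puts Br on the ring face cis to the side chain; the regioisomeric bromohydrin, if formed, carries Br on the same face and converges in step 5.

**Step 5**
Reactants: 11 3-[(1S,3R,4R)-4-bromo-3-hydroxy-4-methylcyclohexyl]-6-methylhept-5-en-2-one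
Product: 14 3-[(1S,3S,4S)-3-bromo-4-chloro-4-methylcyclohexyl]-6-methylhept-5-en-2-one, via chlorosulfite 12 (not isolated), via diaxial bromochloride 13 (not isolated)
Conditions: SOCl2, pyridine, CH2Cl2, −40 → 0 °C; then PhMe, 80 °C
Reagents that add atoms: thionyl chloride, O=S(Cl)Cl
Why: chlorodehydroxylation with neighbouring-bromine participation, in which the anti-periplanar axial Br expels the chlorosulfite to give the bromonium ion on the face cis to the side chain and chloride opens it trans; the kinetic diaxial isomer 13 (Cl secondary, Br tertiary) is converted on warming by the diaxial-to-diequatorial vicinal dihalide (dyotropic) rearrangement into 14 (Br cis-1,3 and Cl trans-1,4 to the side chain), and direct chloride attack at the tertiary carbon gives 14 at once.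

**Step 6**
Reactants: 14 3-[(1S,3S,4S)-3-bromo-4-chloro-4-methylcyclohexyl]-6-methylhept-5-en-2-one
Product: 15 3-[(1S,3S,4S)-3-bromo-4-chloro-4-methylcyclohexyl]-4-[(2S)-3,3-dimethyloxiran-2-yl]butan-2-one
Conditions: 1,2:4,5-di-O-isopropylidene-β-L-erythro-2,3-hexodiulo-2,6-pyranose (enantiomeric Shi ketone, 0.3 equiv), KHSO5 (as Oxone, 2KHSO5·KHSO4·K2SO4), K2CO3, Bu4NHSO4, MeCN–CH2(OMe)2/aq. Na2B4O7 buffer (pH 10.5), 0 °C
Reagents that add atoms: potassium peroxymonosulfate, [K+].[O-]S(=O)(=O)OO
Why: Shi epoxidation of the only alkene, a prenyl-type trisubstituted olefin of the best substrate class, where the L-derived ketone gives the (S)-oxirane under reagent control with no influence from the remote centres.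

**Step 7**
Reactants: 15 3-[(1S,3S,4S)-3-bromo-4-chloro-4-methylcyclohexyl]-4-[(2S)-3,3-dimethyloxiran-2-yl]butan-2-one
Product: 17 laucapyranoid A, (3R)-3-bromo-5-[(1S,3S,4S)-3-bromo-4-chloro-4-methylcyclohexyl]-2,2,6-trimethyl-3,4-dihydro-2H-pyran, via vicinal dibromide 16 (not isolated)
Conditions: Ph3PBr2, 2,6-di-tert-butyl-4-methylpyridine, CH2Cl2, −20 °C → rt; evaporate; (CF3)2CHOH, 25–40 °C
Reagents that add atoms: dibromotriphenylphosphorane, BrP(Br)(c1ccccc1)(c1ccccc1)c1ccccc1
Why: Proposed new method: Ph3PBr2 turns the epoxide into the (5R)-dibromide with inversion at the secondary carbon whichever carbon bromide attacks first; in the ionising solvent the tertiary bromide leaves with anchimeric help from the vicinal Br, the resulting configurationally defined bromonium ion is opened at the tertiary carbon by the ketone oxygen through a six-membered transition state, and the oxocarbenium ion loses H-8 to the hindered base to give the tetrasubstituted enol ether with (3R)-Br and both C3 epimers of 15 converging. The closest known reactions are epoxide-to-dibromide conversion with Ph3PBr2, enantiospecific solvolytic cyclisation of vicinal bromo halides in (CF3)2CHOH, and carbonyl-oxygen capture of halonium ions in halocyclisations of prenylated ketones.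

**Compound list**
1 | (S)-(−)-limonene, (4S)-1-methyl-4-(prop-1-en-2-yl)cyclohex-1-ene | CC(=C)[C@H]1CCC(C)=CC1 | starting material
2 | (1S,4S,6R)-1-methyl-4-(prop-1-en-2-yl)-7-oxabicyclo[4.1.0]heptane | CC(=C)[C@H]1CC[C@]2(C)O[C@@H]2C1 | intermediate
3 | ozonide, 3-methyl-3-[(1R,3S,6S)-6-methyl-7-oxabicyclo[4.1.0]heptan-3-yl]-1,2,4-trioxolane | CC1(OOCO1)[C@H]1CC[C@]2(C)O[C@@H]2C1 | intermediate
4 | 1-[(1R,3S,6S)-6-methyl-7-oxabicyclo[4.1.0]heptan-3-yl]ethan-1-one | CC(=O)[C@H]1CC[C@]2(C)O[C@@H]2C1 | intermediate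
5 | dibromomethane | BrCBr | starting material
6 | 1-bromo-3-methylbut-2-ene (prenyl bromide) | CC(C)=CCBr | starting material
7 | lithium 1,1-dibromo-2-[(1R,3S,6S)-6-methyl-7-oxabicyclo[4.1.0]heptan-3-yl]propan-2-olate | CC(O[Li])(C(Br)Br)[C@H]1CC[C@]2(C)O[C@@H]2C1 | intermediate
8 | lithium 1-[(1R,3S,6S)-6-methyl-7-oxabicyclo[4.1.0]heptan-3-yl]prop-1-en-2-olate | CC(O[Li])=C[C@H]1CC[C@]2(C)O[C@@H]2C1 | intermediate
9 | 6-methyl-3-[(1R,3S,6S)-6-methyl-7-oxabicyclo[4.1.0]heptan-3-yl]hept-5-en-2-one (C3 epimers) | CC(=O)C(CC=C(C)C)[C@H]1CC[C@]2(C)O[C@@H]2C1 | intermediate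
10 | 3-[(1S,3R,4R)-4-bromo-4-methyl-3-(trimethylsilyloxy)cyclohexyl]-6-methylhept-5-en-2-one | CC(=O)C(CC=C(C)C)[C@H]1CC[C@@](C)(Br)[C@H](O[Si](C)(C)C)C1 | intermediate
11 | 3-[(1S,3R,4R)-4-bromo-3-hydroxy-4-methylcyclohexyl]-6-methylhept-5-en-2-one | CC(=O)C(CC=C(C)C)[C@H]1CC[C@@](C)(Br)[C@H](O)C1 | intermediate
12 | chlorosulfite of 11, (1R,2R,5S)-2-bromo-2-methyl-5-(6-methyl-2-oxohept-5-en-3-yl)cyclohexyl chlorosulfite | CC(=O)C(CC=C(C)C)[C@H]1CC[C@@](C)(Br)[C@H](OS(Cl)=O)C1 | intermediate
13 | 3-[(1S,3R,4R)-4-bromo-3-chloro-4-methylcyclohexyl]-6-methylhept-5-en-2-one (trans-diaxial) | CC(=O)C(CC=C(C)C)[C@H]1CC[C@@](C)(Br)[C@H](Cl)C1 | intermediate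
14 | 3-[(1S,3S,4S)-3-bromo-4-chloro-4-methylcyclohexyl]-6-methylhept-5-en-2-one | CC(=O)C(CC=C(C)C)[C@H]1CC[C@](C)(Cl)[C@@H](Br)C1 | intermediate
15 | 3-[(1S,3S,4S)-3-bromo-4-chloro-4-methylcyclohexyl]-4-[(2S)-3,3-dimethyloxiran-2-yl]butan-2-one | CC(=O)C(C[C@@H]1OC1(C)C)[C@H]1CC[C@](C)(Cl)[C@@H](Br)C1 | intermediate
16 | (5R)-5,6-dibromo-3-[(1S,3S,4S)-3-bromo-4-chloro-4-methylcyclohexyl]-6-methylheptan-2-one | CC(=O)C(C[C@@H](Br)C(C)(C)Br)[C@H]1CC[C@](C)(Cl)[C@@H](Br)C1 | intermediate
17 | laucapyranoid A, (3R)-3-bromo-5-[(1S,3S,4S)-3-bromo-4-chloro-4-methylcyclohexyl]-2,2,6-trimethyl-3,4-dihydro-2H-pyran | CC1=C([C@H]2CC[C@](C)(Cl)[C@@H](Br)C2)C[C@@H](Br)C(C)(C)O1 | target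

**Step count**
Total steps: 7. Longest linear sequence: 7.

**Steps most likely to fail, with fallbacks**

Step 3 is the most exposed. Methyl could migrate instead of the cyclohexyl carbon, and the hindered enolate could alkylate poorly or equilibrate before it is trapped. The fallback sets out from 4 and returns at 9. CH2=CHMgBr in THF at −78 °C gives 2-[(1R,3S,6S)-6-methyl-7-oxabicyclo[4.1.0]heptan-3-yl]but-3-en-2-ol F3. N-bromosuccinimide in CH2Cl2 at 0 °C then triggers a bromonium-induced semipinacol shift of the cyclohexyl group to give 4-bromo-3-[(1R,3S,6S)-6-methyl-7-oxabicyclo[4.1.0]heptan-3-yl]butan-2-one F4. Et3N eliminates HBr to give 3-[(1R,3S,6S)-6-methyl-7-oxabicyclo[4.1.0]heptan-3-yl]but-3-en-2-one F5, and conjugate addition of (Me2C=CH)2CuLi in Et2O at −78 °C delivers 9.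

Step 7 is a new combination. The bromonium ion may be lost to elimination or solvent capture, the ring tertiary chloride may ionise, and the enol ether may not survive the medium. The fallback sets out from 15 and returns at 17, and swaps bromonium capture for ketalisation. Li2NiBr4 in THF opens the oxirane at the secondary carbon with inversion to give (5R)-5-bromo-3-[(1S,3S,4S)-3-bromo-4-chloro-4-methylcyclohexyl]-6-hydroxy-6-methylheptan-2-one F6. This closes to the hemiketal (5R)-5-bromo-3-[(1S,3S,4S)-3-bromo-4-chloro-4-methylcyclohexyl]-2,6,6-trimethyloxan-2-ol F7, which is dehydrated with pyridinium p-toluenesulfonate in benzene over 4 Å sieves at 60 °C to 17.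

Step 1 rests on a facial selectivity that I have not seen documented for this substrate, and some isopropenyl epoxidation is possible. The fallback sets out from 1 and returns at 2, and replaces catalyst control by kinetic resolution. m-Chloroperbenzoic acid in CH2Cl2 at 0 °C gives a roughly 1:1 mixture of 2 and (1R,4S,6S)-1-methyl-4-(prop-1-en-2-yl)-7-oxabicyclo[4.1.0]heptane F1. Heating the mixture with pyrrolidine and water opens only F1, by trans-diaxial attack at its secondary carbon, to (1R,2R,4S)-1-methyl-4-(prop-1-en-2-yl)-2-(pyrrolidin-1-yl)cyclohexan-1-ol F2. F2 is removed by acid extraction, and 2 is recovered because it would require attack at the tertiary carbon.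

**Further compounds**
F1 | step 1 | (1R,4S,6S)-1-methyl-4-(prop-1-en-2-yl)-7-oxabicyclo[4.1.0]heptane | CC(=C)[C@H]1CC[C@@]2(C)O[C@H]2C1
F2 | step 1 | (1R,2R,4S)-1-methyl-4-(prop-1-en-2-yl)-2-(pyrrolidin-1-yl)cyclohexan-1-ol | CC(=C)[C@H]1CC[C@@](C)(O)[C@H](N2CCCC2)C1
F3 | step 3 | 2-[(1R,3S,6S)-6-methyl-7-oxabicyclo[4.1.0]heptan-3-yl]but-3-en-2-ol | CC(O)(C=C)[C@H]1CC[C@]2(C)O[C@@H]2C1
F4 | step 3 | 4-bromo-3-[(1R,3S,6S)-6-methyl-7-oxabicyclo[4.1.0]heptan-3-yl]butan-2-one | CC(=O)C(CBr)[C@H]1CC[C@]2(C)O[C@@H]2C1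
F5 | step 3 | 3-[(1R,3S,6S)-6-methyl-7-oxabicyclo[4.1.0]heptan-3-yl]but-3-en-2-one | CC(=O)C(=C)[C@H]1CC[C@]2(C)O[C@@H]2C1
F6 | step 7 | (5R)-5-bromo-3-[(1S,3S,4S)-3-bromo-4-chloro-4-methylcyclohexyl]-6-hydroxy-6-methylheptan-2-one | CC(=O)C(C[C@@H](Br)C(C)(C)O)[C@H]1CC[C@](C)(Cl)[C@@H](Br)C1
F7 | step 7 | (5R)-5-bromo-3-[(1S,3S,4S)-3-bromo-4-chloro-4-methylcyclohexyl]-2,6,6-trimethyloxan-2-ol | CC1(O)OC(C)(C)[C@H](Br)CC1[C@H]1CC[C@](C)(Cl)[C@@H](Br)C1
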